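**Strategy.** The oxolane (O1, C2 aryl, C3 CH2OH, C4 carbinol arm, C5 H2) is disconnected at O1–C5. C5 is the only unsubstituted ring carbon, so it can enter at the carboxyl level. In the key step an asymmetric chromium/nickel alkenylation of 3,4,5-trimethoxybenzaldehyde with a Z-3-iodoacrylate creates the C2 stereocenter, and the benzylic oxygen then closes the ring onto the ester carbon to give a 5-aryl butenolide. Its C=C bond is used to install the C3 and C4 substituents trans to each neighbour (conjugate addition of a masked hydroxymethyl group, enolate aroylation, chelation-controlled reduction). The lactone carbonyl is reduced late to the ring CH2, and the silane is oxidised to the alcohol.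

Key step: step 1

Assumption: the isopropoxysilane is taken to survive BF3·OEt2 at −78 °C in step 5; if it exchanges to the fluorosilane, the oxidation in step 6 is unaffected.

Step 1
Reactants: 1 3,4,5-trimethoxybenzaldehyde; 2 ethyl (Z)-3-iodoprop-2-enoate
Product: 5 (5R)-5-(3,4,5-trimethoxyphenyl)furan-2(5H)-one, via Z-configured silyl ether 3 (not isolated), via Z-configured hydroxy ester 4 (not isolated)
Conditions: CrCl2 (10 mol %), chiral 2-(oxazolin-2-yl)anilide sulfonamide ligand (11 mol %, enantiomer for Re-face addition), 1,8-bis(dimethylamino)naphthalene (11 mol %), NiCl2·(2,9-dimethyl-1,10-phenanthroline) (2 mol %), Mn, Me3SiCl, LiCl, MeCN, rt; then 1 M HCl, THF, rt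
Reagents that add atoms: none
Why: Zerovalent nickel inserts into the C–I bond of 2 with retention and hands the alkenyl group to chromium; the ligand-bound trivalent alkenylchromium adds to the Re face of aldehyde 1, Me3SiCl releases the product as silyl ether 3 and Mn returns chromium to the divalent state. The closest known type is the catalytic asymmetric Nozaki–Hiyama–Kishi alkenylation, and chromium/nickel couplings of Z-3-iodoacrylates with aldehydes are known to end in butenolides. After acidic desilylation the benzylic hydroxyl of 4 attacks the cis-placed ester carbonyl (5-exo-trig acyl substitution, loss of ethanol), so the 2(5H)-furanone ring is closed by the bond between the ring oxygen and the carbonyl carbon. The single new stereocenter, C5 (R), is controlled by the chiral ligand on chromium (catalyst control). The step needs retention of the Z geometry, secured by the stereoretentive oxidative addition and transmetalation of 2, and 1,2-addition to the aldehyde in preference to the ester, secured by the oxophilic, weakly basic alkenylchromium; the acidic work-up avoids base that could epimerise the γ-position.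

Step 2
Reactants: 5 (5R)-5-(3,4,5-trimethoxyphenyl)furan-2(5H)-one; 6 (chloromethyl)dimethyl(propan-2-yloxy)silane; 7 N,3,4-trimethoxy-N-methylbenzamide
Product: 11 (3S,4R,5R)-3-(3,4-dimethoxybenzoyl)-4-{[dimethyl(propan-2-yloxy)silyl]methyl}-5-(3,4,5-trimethoxyphenyl)oxolan-2-one, via Grignard reagent 8 (not isolated), via magnesium enolate 9 (not isolated), via tetrahedral magnesium adduct 10 (not isolated)
Conditions: 6, Mg, THF, reflux; then CuBr·SMe2 (10 mol %), THF, −78 °C, slow addition of 8 to 5; then 7, −78 → 0 °C; aq NH4Cl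
Reagents that add atoms: none
Why: Copper-catalysed conjugate addition of the hydroxymethyl-anion equivalent 8 to the butenolide occurs anti to the C5 aryl group (4,5-trans), and the magnesium enolate 9 is C-acylated by the N-methoxy-N-methylamide 7 anti to the new C4 substituent through the stable chelated adduct 10 (tandem Michael addition/Claisen-type acylation), the 3,4-trans arrangement at the epimerisable C3 also being the thermodynamic one.

Step 3
Reactants: 11 (3S,4R,5R)-3-(3,4-dimethoxybenzoyl)-4-{[dimethyl(propan-2-yloxy)silyl]methyl}-5-(3,4,5-trimethoxyphenyl)oxolan-2-one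
Product: 12 (3S,4R,5R)-3-[(S)-(3,4-dimethoxyphenyl)(hydroxy)methyl]-4-{[dimethyl(propan-2-yloxy)silyl]methyl}-5-(3,4,5-trimethoxyphenyl)oxolan-2-one
Conditions: Zn(BH4)2, Et2O/CH2Cl2, −40 → 0 °C
Reagents that add atoms: none
Why: Chelation-controlled reduction of the β-keto lactone (cyclic Cram model): zinc bridges the ketone and lactone carbonyls and hydride is delivered to the ketone face flanked by the C3–H and not by ring carbon C4, which should give the syn carbinol with (S) configuration at the new stereocenter, while the lactone is not reduced.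

Step 4
Reactants: 12 (3S,4R,5R)-3-[(S)-(3,4-dimethoxyphenyl)(hydroxy)methyl]-4-{[dimethyl(propan-2-yloxy)silyl]methyl}-5-(3,4,5-trimethoxyphenyl)oxolan-2-one
Product: 14 (3S,4R,5R)-3-[(S)-(acetyloxy)(3,4-dimethoxyphenyl)methyl]-4-{[dimethyl(propan-2-yloxy)silyl]methyl}-5-(3,4,5-trimethoxyphenyl)oxolan-2-yl acetate (both C2 epimers), via aluminium lactolate 13 (not isolated)
Conditions: iBu2AlH (2.3 equiv), CH2Cl2, −78 °C; then pyridine, DMAP, Ac2O, −78 °C → rt
Reagents that add atoms: acetic anhydride CC(=O)OC(C)=O
Why: Reductive acetylation of a lactone: at −78 °C the reduction stops at the tetrahedral aluminium lactolate, and acetylation in the same flask traps it and the benzylic aluminium alkoxide as acetates, so the carbonyl is taken to the acetal level and the benzylic oxygen is protected in one operation; the new acetal center is removed in step 5 and its configuration is of no consequence.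

Step 5
Reactants: 14 (3S,4R,5R)-3-[(S)-(acetyloxy)(3,4-dimethoxyphenyl)methyl]-4-{[dimethyl(propan-2-yloxy)silyl]methyl}-5-(3,4,5-trimethoxyphenyl)oxolan-2-yl acetate
Product: 15 (S)-(3,4-dimethoxyphenyl)[(3R,4R,5R)-4-{[dimethyl(propan-2-yloxy)silyl]methyl}-5-(3,4,5-trimethoxyphenyl)oxolan-3-yl]methyl acetate
Conditions: Et3SiH, BF3·OEt2, CH2Cl2, −78 °C
Reagents that add atoms: none
Why: Ionic hydrogenation of the anomeric acetate: BF3 ionises the acetal acetate to the ring oxocarbenium ion, which the silane reduces to the ring CH2, while the much less ionisable benzylic acetate and the benzylic ring ether are expected to survive at −78 °C and no stereocenter is touched.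

Step 6
Reactants: 15 (S)-(3,4-dimethoxyphenyl)[(3R,4R,5R)-4-{[dimethyl(propan-2-yloxy)silyl]methyl}-5-(3,4,5-trimethoxyphenyl)oxolan-3-yl]methyl acetate
Product: 17 (S)-(3,4-dimethoxyphenyl)[(3R,4S,5R)-4-(hydroxymethyl)-5-(3,4,5-trimethoxyphenyl)oxolan-3-yl]methanol, via hydroxy acetate 16 (not isolated)
Conditions: KF, KHCO3, 30% H2O2, THF/MeOH, rt; then K2CO3, MeOH, rt
Reagents that add atoms: hydrogen peroxide OO
Why: Tamao–Kumada oxidation converts the C–Si bond of the alkoxysilane into C–OH with retention at carbon, and mild base-catalysed methanolysis then removes the benzylic acetate without touching any stereocenter, which should give the target.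

**Compound list**

1 | 3,4,5-trimethoxybenzaldehyde | COc1cc(C=O)cc(OC)c1OC | starting material
2 | ethyl (Z)-3-iodoprop-2-enoate | CCOC(=O)/C=C\I | starting material
3 | ethyl (R,Z)-4-(3,4,5-trimethoxyphenyl)-4-[(trimethylsilyl)oxy]but-2-enoate | CCOC(=O)/C=C\[C@@H](O[Si](C)(C)C)c1cc(OC)c(OC)c(OC)c1 | intermediate (not isolated)
4 | ethyl (R,Z)-4-hydroxy-4-(3,4,5-trimethoxyphenyl)but-2-enoate | CCOC(=O)/C=C\[C@@H](O)c1cc(OC)c(OC)c(OC)c1 | intermediate (not isolated)
5 | (5R)-5-(3,4,5-trimethoxyphenyl)furan-2(5H)-one | O=C1C=C[C@H](c2cc(OC)c(OC)c(OC)c2)O1 | intermediate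
6 | (chloromethyl)dimethyl(propan-2-yloxy)silane | CC(C)O[Si](C)(C)CCl | starting material
7 | N,3,4-trimethoxy-N-methylbenzamide | CON(C)C(=O)c1ccc(OC)c(OC)c1 | starting material
8 | {[dimethyl(propan-2-yloxy)silyl]methyl}magnesium chloride | CC(C)O[Si](C)(C)C[Mg]Cl | intermediate (not isolated)
9 | chloromagnesium enolate of (4R,5R)-4-{[dimethyl(propan-2-yloxy)silyl]methyl}-5-(3,4,5-trimethoxyphenyl)oxolan-2-one | C1=C(O[Mg]Cl)O[C@@H](c2cc(OC)c(OC)c(OC)c2)[C@@H]1C[Si](C)(C)OC(C)C | intermediate (not isolated)
10 | chloromagnesium alkoxide of the N-methoxy-N-methyl hemiaminal formed from 9 and 7 | COc1ccc(C(O[Mg]Cl)(N(C)OC)[C@H]2C(=O)O[C@@H](c3cc(OC)c(OC)c(OC)c3)[C@@H]2C[Si](C)(C)OC(C)C)cc1OC | intermediate (not isolated)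
11 | (3S,4R,5R)-3-(3,4-dimethoxybenzoyl)-4-{[dimethyl(propan-2-yloxy)silyl]methyl}-5-(3,4,5-trimethoxyphenyl)oxolan-2-one | COc1ccc(C(=O)[C@H]2C(=O)O[C@@H](c3cc(OC)c(OC)c(OC)c3)[C@@H]2C[Si](C)(C)OC(C)C)cc1OC | intermediate
12 | (3S,4R,5R)-3-[(S)-(3,4-dimethoxyphenyl)(hydroxy)methyl]-4-{[dimethyl(propan-2-yloxy)silyl]methyl}-5-(3,4,5-trimethoxyphenyl)oxolan-2-one | COc1ccc([C@@H](O)[C@H]2C(=O)O[C@@H](c3cc(OC)c(OC)c(OC)c3)[C@@H]2C[Si](C)(C)OC(C)C)cc1OC | intermediate
13 | bis(diisobutylaluminium) derivative of the lactol of 12 (lactolate and benzylic alkoxide) | COc1ccc([C@@H](O[Al](CC(C)C)CC(C)C)[C@H]2C(O[Al](CC(C)C)CC(C)C)O[C@@H](c3cc(OC)c(OC)c(OC)c3)[C@@H]2C[Si](C)(C)OC(C)C)cc1OC | intermediate (not isolated)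
14 | (3S,4R,5R)-3-[(S)-(acetyloxy)(3,4-dimethoxyphenyl)methyl]-4-{[dimethyl(propan-2-yloxy)silyl]methyl}-5-(3,4,5-trimethoxyphenyl)oxolan-2-yl acetate (both C2 epimers) | COc1ccc([C@@H](OC(C)=O)[C@H]2C(OC(C)=O)O[C@@H](c3cc(OC)c(OC)c(OC)c3)[C@@H]2C[Si](C)(C)OC(C)C)cc1OC | intermediate
15 | (S)-(3,4-dimethoxyphenyl)[(3R,4R,5R)-4-{[dimethyl(propan-2-yloxy)silyl]methyl}-5-(3,4,5-trimethoxyphenyl)oxolan-3-yl]methyl acetate | COc1ccc([C@@H](OC(C)=O)[C@H]2CO[C@@H](c3cc(OC)c(OC)c(OC)c3)[C@@H]2C[Si](C)(C)OC(C)C)cc1OC | intermediate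
16 | (S)-(3,4-dimethoxyphenyl)[(3R,4S,5R)-4-(hydroxymethyl)-5-(3,4,5-trimethoxyphenyl)oxolan-3-yl]methyl acetate | COc1ccc([C@@H](OC(C)=O)[C@H]2CO[C@@H](c3cc(OC)c(OC)c(OC)c3)[C@@H]2CO)cc1OC | intermediate (not isolated)
17 | (S)-(3,4-dimethoxyphenyl)[(3R,4S,5R)-4-(hydroxymethyl)-5-(3,4,5-trimethoxyphenyl)oxolan-3-yl]methanol | COc1ccc([C@@H](O)[C@H]2CO[C@@H](c3cc(OC)c(OC)c(OC)c3)[C@@H]2CO)cc1OC | target

Total steps: 6. Longest linear sequence: 6 steps (1 → 5 → 11 → 12 → 14 → 15 → 17).

**Steps most likely to fail**

Step 1. The chromium catalyst may discriminate the faces of the electron-rich aldehyde poorly, or the configuration may erode through deprotonation of the acidic γ-position of the butenolide. The fallback sets out from 1. Addition of methyl propiolate with ZnMe2 and the ProPhenol ligand enantiomer that delivers the (S)-carbinol (toluene, 0 °C) should give methyl (S)-4-hydroxy-4-(3,4,5-trimethoxyphenyl)but-2-ynoate F1. Cis-selective semihydrogenation (H2, Pd/CaCO3 poisoned with Pb(OAc)2, quinoline, EtOAc) should give methyl (R,Z)-4-hydroxy-4-(3,4,5-trimethoxyphenyl)but-2-enoate F2, which lactonises in the flask and comes back to the route at 5.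

Step 2. The basic organomagnesium reagent may abstract the C5 proton of 5 (racemisation, isomerisation to the 2-oxyfuran) in competition with conjugate addition, and the magnesium enolate may be acylated incompletely. The fallback sets out from 5 and separates the two bond formations. A stoichiometric magnesium cuprate made from 8 and CuI, accelerated by Me3SiCl (THF, −78 °C), should outrun proton transfer and give trimethyl{[(2R,3R)-3-{[dimethyl(propan-2-yloxy)silyl]methyl}-2-(3,4,5-trimethoxyphenyl)-2,3-dihydrofuran-5-yl]oxy}silane F3. Mild aqueous acid should hydrolyse it to (4R,5R)-4-{[dimethyl(propan-2-yloxy)silyl]methyl}-5-(3,4,5-trimethoxyphenyl)oxolan-2-one F4. A separate Claisen-type acylation of its lithium enolate (LiN(SiMe3)2, THF, −78 °C, then 7) comes back to the route at 11.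

Step 3. Facial selectivity may be insufficient if an open, non-chelated transition state competes with the zinc chelate. The fallback sets out from 11 and replaces substrate control by catalyst control: asymmetric transfer hydrogenation under dynamic kinetic resolution conditions (RuCl(p-cymene)[(S,S)-TsDPEN], HCO2H/Et3N, DMF, rt). The catalyst should fix the (S) carbinol and the epimerisable C3 should settle trans to C4, coming back to the route at 12 without any new compound.

Further compounds
F1 | step 1 | methyl (S)-4-hydroxy-4-(3,4,5-trimethoxyphenyl)but-2-ynoate | COC(=O)C#C[C@@H](O)c1cc(OC)c(OC)c(OC)c1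
F2 | step 1 | methyl (R,Z)-4-hydroxy-4-(3,4,5-trimethoxyphenyl)but-2-enoate | COC(=O)/C=C\[C@@H](O)c1cc(OC)c(OC)c(OC)c1
F3 | step 2 | trimethyl{[(2R,3R)-3-{[dimethyl(propan-2-yloxy)silyl]methyl}-2-(3,4,5-trimethoxyphenyl)-2,3-dihydrofuran-5-yl]oxy}silane | C1=C(O[Si](C)(C)C)O[C@@H](c2cc(OC)c(OC)c(OC)c2)[C@@H]1C[Si](C)(C)OC(C)C
F4 | step 2 | (4R,5R)-4-{[dimethyl(propan-2-yloxy)silyl]methyl}-5-(3,4,5-trimethoxyphenyl)oxolan-2-one | C1C(=O)O[C@@H](c2cc(OC)c(OC)c(OC)c2)[C@@H]1C[Si](C)(C)OC(C)C
F0 | step 3 | none | none
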